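## Structural features

The target is a briarane. A cyclohexane (ring A: C1, C10–C14) is trans-fused through C1–C10 to a ten-membered carbocycle (C1–C10). That ring carries a trans-fused α-methyl-β-hydroxy-γ-lactone (C7–O–C19(=O)–C17–C8).

Ring A holds six contiguous stereocentres: C10, the quaternary C1 (methyl C15), C14, C13, C12 and the spiro-epoxide carbon C11. The oxygens on C14, C13, C12 and C11 all lie on the face opposite to the C1 methyl group. O13 carries a 4-methylpentanoate; O2, O9, O12 and O14 carry acetates.

The large ring adds C2 (next to the quaternary C1) and C9 (next to C10). It also holds the cluster C6 (secondary allylic chloride beside the C5 exo-methylene), C7 (lactone oxygen), C8 (tertiary alcohol) and C17.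

Fragile groups are:
- the 2,2-disubstituted epoxide (acids, Lewis acids);
- the allylic chloride (reduction, allylic substitution, elimination toward C7);
- the β-hydroxy lactone (retro-aldol, dehydration);
- five esters of two kinds (acyl migration, base);
- every ring A carbonyl intermediate that has O14 in the β-position (elimination).

The real difficulties are the quaternary C1 with three stereogenic neighbours, the closure of a ten-membered ring that must deliver the 6,7-anti chlorohydrin, and the differentiation of six oxygen functions.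

The key step exploits the row C14–C1–C10 of ring A, with C2 cis to O14 and trans to C9. This is the substitution pattern of an endo [4+2] adduct of an (E)-2-methyl enal (C2, C1, C15, C10, C9) with a 1-alkoxy-3-silyloxy diene (C14–C11). The adduct also keeps a C12 enol ether from which O13, C20 and O12 can be introduced.

## Logic of the disconnections

**53 ⇐ 52 ⇐ 51.** Bond cut: the O14–acetyl bond, preceded by release of O14 from its 4-methoxybenzyl ether. The C14 ether is needed early for chelation and can be removed last under neutral oxidative conditions beside the epoxide, the allylic chloride and the hydroxy lactone. The other three acetates are installed one at a time as each alcohol appears, so no polyol is handled. The forward step must acetylate a hindered axial alcohol without touching the tertiary 8-OH.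

**51 ⇐ 49 (through 50).** Bond cut: C8–C17, the carbon–carbon bond of the lactone. This removes C17, C18 and C19 as the acyl group of 46 and turns the tertiary carbinol into a ketone. The forward Reformatsky closure must give the trans-fused lactone (O8 cis to C6) and place the C17 methyl group cis to O8; both are left to the ring.

**49 ⇐ 48 ⇐ 47 ⇐ 45 ⇐ 43 (through 44).** Bond cut: C6–C7, which opens the ten-membered ring. This is the only bond of the large ring flanked by two heteroatom-bearing stereocentres that an allylmetal addition can create together with the C5 exo-methylene. The precursor 43 is acyclic between C2 and C9. The forward step must give the 6,7-anti chlorohydrin and the 7,8-anti relationship, the latter relayed from the temporary silyloxy centre C8, which is later oxidised.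

**43 ⇐ 41 ⇐ 40 ⇐ 39 ⇐ 38 ⇐ 33 + 37.** Bond cut: C8–C9. The three-carbon unit C7–C8(O)–C9(O) comes from one allylboration. Hydride addition to a C9 ketone, not carbon addition to the C9 aldehyde, is predicted to give the required 9S centre, so the allylboration sets only C8 and C9 is corrected through 39. The forward steps need a Lewis-acid-free allylation that the epoxide tolerates.

**33 ⇐ 32 ⇐ 31 ⇐ 30 ⇐ 29 ⇐ 28 ⇐ 27 ⇐ 25 (through 26).** Bonds cut: C11–C20, C11–O(epoxide), C20–O and the C12–H bond of the carbinol. The whole C11/C12 array is derived from a C12 ketone and formaldehyde. The forward steps need regioselective methylenation at C11, hydride delivery to the β face of C12, and epoxidation directed by the 12α-hydroxyl.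

**25 ⇐ 23 + 24; 23 ⇐ 20 (through 21 and 22).** Bonds cut: O13–acyl and C13–O. The C12 enol ether of the cycloadduct is the natural site for oxygenation. The ester is introduced with inversion so that the kinetically expected 13β-alcohol ends as the 13α-ester. The forward steps need facial control in the oxidation and an SN2 reaction at a hindered, ketone-activated carbon.

**20 ⇐ 19 ⇐ 8 + 17 (through 18).** Bond cut: C2–C3. The complete C3–C6/C16 chain, already carrying the chloroalkene, is added as a Grignard reagent. The forward addition must set C2 by 1,3-chelation with the C14 ether.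

**8 ⇐ 3 + 7.** Bonds cut: C1–C14 and C10–C11. One cycloaddition builds ring A and three stereocentres from two achiral four-carbon pieces. The forward step needs catalyst-controlled facial selectivity, endo selectivity and regiocontrol.

**17 ⇐ 16 ⇐ 13 ⇐ 12 ⇐ 9 + 10; 37 ⇐ 36 ⇐ 34 + 35; 3 ⇐ 2 ⇐ 1; 7 ⇐ 6 ⇐ 4 + 5.** The building blocks go back to commercial materials. The demand is a geometrically defined chloroalkene in 12 and (E) geometry in 3, 7 and 37.

## Other disconnections considered

**Alternative 1:** The cut is made at C9–C10 and C1–C2 in one operation. In the forward direction, i-PrO(Me)2SiCH2MgCl with CuBr·SMe2 adds to C10 of enone A2. The enolate is transmetallated with ZnCl2 and adds through C1 to aldehyde A3, giving A1.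
- In its favour: two carbon–carbon bonds and three stereocentres (C10, C1, C2) are made in one flask. The C2–C7 chain arrives complete. Ring A of A1 already carries O12 and O13 and has carbonyl groups at C11 and C14.
- Against it here: all selectivity is substrate-derived. The cuprate face depends on an acetonide two atoms away, and C2 depends on the aldol geometry of a fully substituted zinc enolate. O12 and O13 are tied in one acetonide although they need different esters. The C14 ketone must still be reduced to the axial alcohol. The chain ends in a C5=C6 alkene with the C16 methyl group, so the chlorine and the exo-methylene must be made late by an allylic transposition whose C6 configuration is not designed in. The large ring would then be closed at C7–C8 or C8–C9.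
- Comparison: on step economy toward a functionalised ring A with its chain, A1 is better than the chosen plan, which needs steps 6–14 for the same ground. On control of absolute configuration and of C2, C13 and C6, the chosen plan is better defined. Mechanistically both rely on well-known reaction types.

**Alternative 2:** The ten-membered ring is not closed but uncovered. The C2=C7 double bond of tricycle A5, reached from the aromatic template A6, is cleaved by ozone (or RuO4 from RuCl3 and NaIO4) to diketone A4.
- In its favour: there is no medium-ring closure at all. The stereocentres around C8–C10 are set on a rigid fused framework. The starting material is cheap and enantiopure with a suitable methyl-bearing quaternary centre.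
- Against it here: the carbons of A6 fit the target poorly. Its saturated ring has three unfunctionalised methylene groups where O12, O13 and O14 are needed, and a carboxyl-bearing quaternary carbon where C11 must become a spiro-epoxide. The isopropyl group has to be degraded, and the C17–C19 unit has to be added. After cleavage, A4 is a 1,6-diketone prone to transannular aldol reaction, and its two ketones must be told apart before C2 is reduced and C5–C7 are elaborated on a flexible ring.
- Comparison: on the mechanism of ring formation, oxidative cleavage is more dependable than step 28 of the chosen plan, and this point goes to the alternative. On structural fit and step economy it is clearly worse.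

**Alternative 3:** The cut is C8–C17. Rh2(O2CCPh3)4 decomposes the diazo ester A8, and the carbenoid inserts into the C8–H bond with retention to give A7.
- In its favour: no C8 ketone is needed, so the epimerisable β-chloro diacyloxy ketone 49 is avoided. The conditions are neutral. The tertiary C–O centre comes from a secondary ether whose configuration is easy to set. The bulky carboxylate ligands disfavour the 1,2-hydride shift of the α-methyl carbenoid.
- Against it here: competing insertion or cyclopropanation at other sites (exocyclic alkenes, silyl ethyl groups) is possible. C17 is set only by the insertion transition state. The diazo ester has to be installed. It is also a disconnection of the lactone, not of the carbocyclic skeleton, so it cannot replace a ring A or large-ring strategy.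
- Comparison: for the lactone itself it is the equal of step 32 in expected selectivity and better in functional-group tolerance and step count (three operations against four). The chosen route already builds the 8-silyloxy centre with the configuration this insertion needs, so it is kept as the fallback for step 32.

Key step: step 5

## Remarks on the chemistry (assumptions)

- **Locants and faces.** Briarane locants C1–C20 are used throughout. In ring A, β is the face of the C1 methyl group and α the opposite face.
- **Structure check.** The enal 3, the diene skeleton and adduct 8 were checked atom by atom against the target. 8 (C2 cis to O14, trans to C9; 1R,2S,6S) already has the required configuration at C1, C10 and C14, so no structural correction is needed.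
- **Diene protecting group.** The diene carries a triethylsilyl and not a tert-butyldimethylsilyl enol ether. After the Rubottom step, O13 must be freed beside two primary TBS ethers.
- **Catalyst antipode.** The (R) antipode is assigned from the usual pre-transition-state model for 2-substituted enals. If the sense of induction were opposite for this enal, the (S) antipode would be used and nothing else would change.
- **C13 facial selectivity.** The peracid in step 12 is assumed to attack anti to the pseudoaxial C14 ether. The opposite outcome is covered under the least certain steps.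

## Route

Step 1
Reactants: 1 (E)-4-acetoxy-2-methylbut-2-enal
Product: 2 (E)-4-hydroxy-2-methylbut-2-enal
Conditions: K2CO3 (cat.), MeOH, 0 °C
Reagents that add atoms: none
Why: Mild transesterification of the primary allylic acetate with methanol; the (E) geometry prevents lactol formation and low temperature suppresses conjugate addition.

Step 2
Reactants: 2 (E)-4-hydroxy-2-methylbut-2-enal
Product: 3 (E)-4-(tert-butyldimethylsilyloxy)-2-methylbut-2-enal
Conditions: TBSCl, imidazole, CH2Cl2, 0 °C
Reagents that add atoms: tert-butyldimethylsilyl chloride CC(C)(C)[Si](C)(C)Cl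
Why: Standard silylation of a primary alcohol; the silyl ether is a weak donor and does not compete with the formyl group for the Lewis acid in step 5.

Step 3
Reactants: 4 (E)-4-methoxybut-3-en-2-one; 5 4-methoxybenzyl alcohol
Product: 6 (E)-4-(4-methoxybenzyloxy)but-3-en-2-one
Conditions: PPTS (cat.), toluene, 80 °C, removal of MeOH
Reagents that add atoms: none
Why: Acid-catalysed vinylogous transesterification (addition–elimination at C4); removal of methanol drives the exchange and the (E) isomer is the stable one.

Step 4
Reactants: 6 (E)-4-(4-methoxybenzyloxy)but-3-en-2-one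
Product: 7 (E)-1-(4-methoxybenzyloxy)-3-(triethylsilyloxy)buta-1,3-diene
Conditions: Et3SiOTf, Et3N, Et2O, 0 °C
Reagents that add atoms: triethylsilyl trifluoromethanesulfonate CC[Si](CC)(CC)OS(=O)(=O)C(F)(F)F
Why: Soft enolisation of the methyl ketone gives the cross-conjugated silyl dienol ether with retention of the (E) enol ether.

Step 5
Reactants: 3 (E)-4-(tert-butyldimethylsilyloxy)-2-methylbut-2-enal; 7 (E)-1-(4-methoxybenzyloxy)-3-(triethylsilyloxy)buta-1,3-diene
Product: 8 ring A aldehyde (1R,2S,6S)-6-[(tert-butyldimethylsilyloxy)methyl]-2-(4-methoxybenzyloxy)-1-methyl-4-(triethylsilyloxy)cyclohex-3-ene-1-carbaldehyde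
Conditions: (R)-B-(2-methylphenyl)oxazaborolidine of α,α-diphenylprolinol·HN(SO2CF3)2 (20 mol %), CH2Cl2, −78 → −40 °C; Et3N quench
Reagents that add atoms: none
Why: The formyl group of 3 binds to the cationic boron anti to the alkenyl group and is held by a formyl C–H···O contact, which lowers the LUMO and lays one face of the s-trans enal against an aryl group of the catalyst; 7 adds to the open face in a concerted but asynchronous [4+2] cycloaddition in which the nucleophilic CH2 terminus (C11) bonds to the enal β-carbon (C10) ahead of the bond from the oxygenated terminus (C14) to the α-carbon (C1). The closest known reaction type is the oxazaborolidinium-catalysed Diels–Alder reaction of 2-substituted enals with 2-silyloxy and 1-oxy-3-silyloxy dienes. Ring A is closed by this suprafacial six-electron cycloaddition, the only ring-forming event of the step. C1 and C10 are set by the catalyst-controlled face of the dienophile together with the (E) geometry of 3, which places C2 and C9 trans. C14 is set by the endo position of the complexed formyl group and the (E) enol ether of 7, which places C2 cis to O14. Regiochemistry follows from the push–pull polarisation of 7 (largest HOMO coefficient at C11) and of the complexed enal (largest LUMO coefficient at C10). The step needs selectivity for the C=C over the C=O bond of the enal and enough reactivity from a β-substituted dienophile; the tight two-point binding of the 2-methyl enal, the strongly activating triflimide salt, low temperature and an excess of 7 are chosen to secure both.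

Step 6
Reactants: 9 prop-2-yn-1-ol; 10 allylmagnesium bromide
Product: 12 (Z)-2-(chloromethylene)pent-4-en-1-ol, via cyclic alkenylmagnesium alkoxide 11 (not isolated)
Conditions: 10 (2.5 equiv), Et2O, 0 °C → rt; then N-chlorosuccinimide, THF, −30 °C → rt
Reagents that add atoms: N-chlorosuccinimide O=C1CCC(=O)N1Cl
Why: Alkoxide-directed anti-carbomagnesiation puts the allyl group on the inner alkyne carbon and magnesium on the terminus, held cis to CH2O in a five-membered chelate; electrophilic chlorination of the alkenyl–magnesium bond with retention fixes the (Z)-chloroalkene.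

Step 7
Reactants: 12 (Z)-2-(chloromethylene)pent-4-en-1-ol
Product: 13 (Z)-tert-butyl{[2-(chloromethylene)pent-4-en-1-yl]oxy}dimethylsilane
Conditions: TBSCl, imidazole, CH2Cl2, rt
Reagents that add atoms: tert-butyldimethylsilyl chloride CC(C)(C)[Si](C)(C)Cl
Why: Standard silylation of the primary allylic alcohol.

Step 8
Reactants: 13 (Z)-tert-butyl{[2-(chloromethylene)pent-4-en-1-yl]oxy}dimethylsilane
Product: 16 (Z)-4-(tert-butyldimethylsilyloxy)-3-(chloromethylene)butan-1-ol, via methoxy hydroperoxide 14 (not isolated), via β,γ-unsaturated aldehyde 15 (not isolated)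
Conditions: O3, CH2Cl2–MeOH, −78 °C (indicator end point); then NaBH4, −78 → 0 °C
Reagents that add atoms: ozone [O-][O+]=O
Why: Ozonolysis is selective for the electron-rich terminal vinyl group over the chlorine-deactivated trisubstituted alkene; reduction in the same flask avoids isolating the isomerisation-prone β,γ-unsaturated aldehyde.

Step 9
Reactants: 16 (Z)-4-(tert-butyldimethylsilyloxy)-3-(chloromethylene)butan-1-ol
Product: 17 (Z)-[4-bromo-2-(chloromethylene)butoxy](tert-butyl)dimethylsilane
Conditions: CBr4, PPh3, CH2Cl2, 0 °C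
Reagents that add atoms: carbon tetrabromide BrC(Br)(Br)Br
Why: Appel bromination of a primary alcohol under neutral conditions.

Step 10
Reactants: 8 ring A aldehyde (1R,2S,6S)-6-[(tert-butyldimethylsilyloxy)methyl]-2-(4-methoxybenzyloxy)-1-methyl-4-(triethylsilyloxy)cyclohex-3-ene-1-carbaldehyde; 17 (Z)-[4-bromo-2-(chloromethylene)butoxy](tert-butyl)dimethylsilane
Product: 19 C2 alcohol (2S): 8 with CHO converted into CH(OH)CH2CH2C(=CHCl)CH2OTBS (Z), via Grignard reagent 18 (not isolated)
Conditions: 17, Mg, THF; then 8, MgBr2·OEt2, CH2Cl2, −78 °C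
Reagents that add atoms: none
Why: Grignard addition under 1,3-chelation control: magnesium bridges the formyl oxygen and the C14 4-methoxybenzyl ether, and the nucleophile enters the carbonyl face beside the small C1 methyl group, away from ring A, which gives the 2S carbinol. The alkenyl chloride does not insert magnesium and the triethylsilyl enol ether is inert at −78 °C.

Step 11
Reactants: 19 C2 alcohol (2S): 8 with CHO converted into CH(OH)CH2CH2C(=CHCl)CH2OTBS (Z)
Product: 20 C2 acetate of 19
Conditions: Ac2O, pyridine, DMAP (cat.), CH2Cl2, rt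
Reagents that add atoms: acetic anhydride CC(=O)OC(C)=O
Why: Acylation of the hindered secondary alcohol installs the final C2 acetate before any other hydroxyl group exists.

Step 12
Reactants: 20 C2 acetate of 19
Product: 23 13β-hydroxy 12-ketone: 20 with the enol ether converted into C12=O and 13β-OH, via silyloxy oxirane 21 (not isolated), via 13β-triethylsilyloxy ketone 22 (not isolated)
Conditions: mCPBA, NaHCO3, CH2Cl2, −20 °C; then PPTS, MeOH, 0 °C
Reagents that add atoms: 3-chloroperoxybenzoic acid O=C(OO)c1cccc(Cl)c1
Why: Rubottom oxidation: the peracid epoxidises the electron-rich enol ether anti to the pseudoaxial allylic C14 ether (β face), silyl migration opens the silyloxy oxirane, and mild methanolysis removes the triethylsilyl group while the primary TBS ethers stay.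

Step 13
Reactants: 23 13β-hydroxy 12-ketone: 20 with the enol ether converted into C12=O and 13β-OH; 24 4-methylpentanoic acid
Product: 25 13α-(4-methylpentanoyloxy) 12-ketone
Conditions: PPh3, DIAD, toluene, 0 °C → rt
Reagents that add atoms: none
Why: Mitsunobu esterification: the carboxylate displaces the axial oxyphosphonium group at the ketone-activated C13 with inversion, giving the 13α (equatorial) ester, which is also the more stable epimer.

Step 14
Reactants: 25 13α-(4-methylpentanoyloxy) 12-ketone
Product: 27 11-methylene 12-ketone (exocyclic enone: C20 installed), via Mannich base 26 (not isolated)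
Conditions: (CH2O)n, i-Pr2NH·CF3CO2H, THF, 65 °C
Reagents that add atoms: formaldehyde (as paraformaldehyde) C=O
Why: Mannich-type α-methylenation: only C11 has two α-hydrogens, so aminomethylation there is followed by β-elimination of the amine. Enolisation toward the acyloxy-bearing C13 is slow under these weakly acidic conditions, which also keeps the β-oxygen at C14 from being eliminated.

Step 15
Reactants: 27 11-methylene 12-ketone (exocyclic enone: C20 installed)
Product: 28 12α-allylic alcohol
Conditions: NaBH4, CeCl3·7H2O, MeOH–THF, −78 °C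
Reagents that add atoms: none
Why: Luche reduction gives clean 1,2-reduction of the enone; hydride approach from the α face is blocked by the axial C14 ether, so hydride enters from the β face and the axial 12α-alcohol results.

Step 16
Reactants: 28 12α-allylic alcohol
Product: 29 11α,20-epoxy 12α-alcohol
Conditions: VO(acac)2 (cat.), t-BuOOH, CH2Cl2, 0 °C
Reagents that add atoms: tert-butyl hydroperoxide CC(C)(C)OO
Why: Hydroxyl-directed epoxidation: the vanadium alkoxide of the 12α-hydroxyl delivers oxygen to the α face of the exocyclic alkene, giving the spiro-epoxide with oxygen α and C20 β; the chloroalkene is too electron-poor to react.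

Step 17
Reactants: 29 11α,20-epoxy 12α-alcohol
Product: 30 12α-acetate of 29
Conditions: Ac2O, pyridine, DMAP (cat.), CH2Cl2, rt
Reagents that add atoms: acetic anhydride CC(=O)OC(C)=O
Why: Acylation of the axial allylic-type alcohol under non-alkoxide conditions, so that neither epoxide migration nor acyl migration from O13 can occur.

Step 18
Reactants: 30 12α-acetate of 29
Product: 31 9,16-diol (both primary TBS ethers removed)
Conditions: Bu4NF, AcOH, THF, 0 °C → rt
Reagents that add atoms: none
Why: Buffered fluoride cleaves both primary silyl ethers; acetic acid prevents alkoxide-induced acyl migration and opening of the epoxide by the new C9 hydroxyl.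

Step 19
Reactants: 31 9,16-diol (both primary TBS ethers removed)
Product: 32 16-chloride 9-alcohol
Conditions: N-chlorosuccinimide, Me2S, CH2Cl2, −25 → 0 °C
Reagents that add atoms: N-chlorosuccinimide O=C1CCC(=O)N1Cl
Why: Corey–Kim halogenation: the allylic alkoxysulfonium salt collapses to the primary allylic chloride, while the saturated C9 alkoxysulfonium salt is stable without base and returns the alcohol on work-up.

Step 20
Reactants: 32 16-chloride 9-alcohol
Product: 33 C9 aldehyde
Conditions: Dess–Martin periodinane, NaHCO3, CH2Cl2, 0 °C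
Reagents that add atoms: none
Why: Dess–Martin oxidation under buffered, base-free conditions; the equatorial C11–O bond is poorly aligned with the C9/C10 enol π system, which protects the β,γ-epoxy aldehyde from eliminative ring opening.

Step 21
Reactants: 34 tert-butyldimethyl(prop-2-yn-1-yloxy)silane; 35 pinacolborane (4,4,5,5-tetramethyl-1,3,2-dioxaborolane)
Product: 36 (E)-tert-butyldimethyl{[3-(4,4,5,5-tetramethyl-1,3,2-dioxaborolan-2-yl)allyl]oxy}silane
Conditions: Cp2Zr(H)Cl (cat.), Et3N (cat.), neat, 40 °C
Reagents that add atoms: none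
Why: Zirconium-catalysed syn-hydroboration of the terminal alkyne places boron on the terminal carbon and gives the (E)-alkenylboronate.

Step 22
Reactants: 36 (E)-tert-butyldimethyl{[3-(4,4,5,5-tetramethyl-1,3,2-dioxaborolan-2-yl)allyl]oxy}silane
Product: 37 (E)-tert-butyldimethyl{[3-(4,4,5,5-tetramethyl-1,3,2-dioxaborolan-2-yl)prop-1-en-1-yl]oxy}silane
Conditions: [Ir(C8H12)(PMePh2)2]PF6 (cat., activated with H2), THF, rt
Reagents that add atoms: none
Why: Iridium-hydride catalysed 1,3-hydrogen shift moves the double bond into conjugation with oxygen and gives the (E)-γ-silyloxyallylboronate.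

Step 23
Reactants: 33 C9 aldehyde; 37 (E)-tert-butyldimethyl{[3-(4,4,5,5-tetramethyl-1,3,2-dioxaborolan-2-yl)prop-1-en-1-yl]oxy}silane
Product: 38 (8S,9R)-homoallylic alcohol (8,9-anti): 9-hydroxy 8-OTBS with C7 as a vinyl group
Conditions: toluene, 4 Å MS, 40 °C; N(CH2CH2OH)3 work-up
Reagents that add atoms: none
Why: Allylboration through a closed chair transition state turns the (E)-enol ether geometry into the 8,9-anti relationship without any Lewis acid. The aldehyde is attacked on its sterically preferred face (quaternary C1 anti to the incoming carbon), so C8 is formed in the configuration needed later and C9 as the epimer to be corrected.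

Step 24
Reactants: 38 (8S,9R)-homoallylic alcohol (8,9-anti): 9-hydroxy 8-OTBS with C7 as a vinyl group
Product: 39 C9 ketone
Conditions: Dess–Martin periodinane, NaHCO3, CH2Cl2, 0 °C
Reagents that add atoms: none
Why: Neutral Dess–Martin oxidation; the absence of base keeps the α-silyloxy β,γ-unsaturated ketone from epimerising at C8 or moving its alkene into conjugation.

Step 25
Reactants: 39 C9 ketone
Product: 40 (8S,9S)-alcohol (8,9-syn)
Conditions: LiBH(s-Bu)3, THF, −78 °C; NH4Cl
Reagents that add atoms: none
Why: Ketone reduction by a bulky borohydride under non-chelating 1,2-induction: hydride attacks anti to the quaternary C1 on C10 and anti to the silyloxy group on C8. The two effects reinforce each other and give the 9S alcohol syn to O8.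

Step 26
Reactants: 40 (8S,9S)-alcohol (8,9-syn)
Product: 41 9-acetate of 40
Conditions: Ac2O, pyridine, DMAP (cat.), CH2Cl2, 0 °C → rt
Reagents that add atoms: acetic anhydride CC(=O)OC(C)=O
Why: Acylation installs the final C9 acetate; the primary allylic chloride is not displaced by pyridine at this temperature.

Step 27
Reactants: 41 9-acetate of 40
Product: 43 C7 aldehyde (8R,9S): α-silyloxy β-acetoxy aldehyde, via vicinal diol 42 (not isolated)
Conditions: OsO4 (cat.), NaIO4, 2,6-lutidine, dioxane–H2O, rt
Reagents that add atoms: osmium tetroxide O=[Os](=O)(=O)=O; sodium periodate [Na+].[O-]I(=O)(=O)=O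
Why: Lemieux–Johnson cleavage: osmylation is selective for the monosubstituted vinyl group (the chloroalkene is deactivated) and periodate cleaves the diol; ozone is avoided because of the 4-methoxybenzyl ether.

Step 28
Reactants: 43 C7 aldehyde (8R,9S): α-silyloxy β-acetoxy aldehyde
Product: 45 ten-membered chlorohydrin (6S,7R,8S,9S): 6-chloro-7-hydroxy-5(16)-ene with 8-OTBS, via allylchromium species 44 (not isolated)
Conditions: CrCl2 (4 equiv), THF–DMF, high dilution, 0 °C → rt
Reagents that add atoms: none
Why: Nozaki–Hiyama–Kishi allylation run intramolecularly: divalent chromium inserts into the primary allylic C–Cl bond (the alkenyl chloride is inert without nickel), and the 3-chloroallylchromium species equilibrates by 1,3-metal shift and adds through its chlorine-bearing terminus to the aldehyde in a chair transition state. This closes the ten-membered ring, creates the C5=C16 exo-methylene and gives the 6,7-anti chlorohydrin, while C7 is set 7,8-anti by 1,2-induction from the α-silyloxy centre. Chromium-mediated additions of 3-chloroallyl halides to aldehydes and ten-membered ring closures by allylchromium addition are both established.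

Step 29
Reactants: 45 ten-membered chlorohydrin (6S,7R,8S,9S): 6-chloro-7-hydroxy-5(16)-ene with 8-OTBS; 46 2-bromopropanoyl bromide
Product: 47 7-O-(2-bromopropanoyl) ester of 45 (both epimers at the bromine-bearing carbon)
Conditions: pyridine, CH2Cl2, −30 °C
Reagents that add atoms: none
Why: Acylation of the only free hydroxyl group with an acid bromide; pyridine is too weak a base to close the chlorohydrin to an epoxide.

Step 30
Reactants: 47 7-O-(2-bromopropanoyl) ester of 45 (both epimers at the bromine-bearing carbon)
Product: 48 8-alcohol (TBS ether removed)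
Conditions: HF·pyridine, pyridine, THF, 0 °C → rt
Reagents that add atoms: none
Why: Weakly acidic fluoride cleaves the secondary silyl ether without generating an alkoxide, so the flanking acyl groups on O7 and O9 do not migrate; substituted epoxides and α-bromo esters tolerate this reagent.

Step 31
Reactants: 48 8-alcohol (TBS ether removed)
Product: 49 8-ketone
Conditions: Dess–Martin periodinane, NaHCO3, CH2Cl2, 0 °C
Reagents that add atoms: none
Why: Neutral Dess–Martin oxidation; base is excluded because C7–H is α to the new ketone and β to the C6 chloride.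

Step 32
Reactants: 49 8-ketone
Product: 51 lactone: 14-O-(4-methoxybenzyl) ether of the 14-deacetyl target, via samarium ester enolate 50 (not isolated)
Conditions: SmI2 (2.2 equiv), THF, −78 °C
Reagents that add atoms: none
Why: Intramolecular Reformatsky reaction: SmI2 reduces the C–Br bond much faster than the ketone, and the ester enolate of trivalent samarium adds to the neighbouring C8 carbonyl group. Only the trans fusion of the five- and ten-membered rings is geometrically reasonable, which places O8 cis to C6 (8R), and in the chelated transition state the C17 methyl group points away from C9 (17R).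

Step 33
Reactants: 51 lactone: 14-O-(4-methoxybenzyl) ether of the 14-deacetyl target
Product: 52 14-deacetyl target (14α-alcohol)
Conditions: DDQ, CH2Cl2–pH 7 buffer, 0 °C
Reagents that add atoms: none
Why: Oxidative cleavage of the 4-methoxybenzyl ether under neutral conditions; no neighbouring free hydroxyl group is present that could trap the oxocarbenium ion as an acetal.

Step 34
Reactants: 52 14-deacetyl target (14α-alcohol)
Product: 53 CNP0196150.1 (1S,2S,6S,7R,8R,9S,10S,11R,12R,13R,14R,17R)-2,9,12,14-tetraacetoxy-6-chloro-11,20-epoxy-8-hydroxy-13-(4-methylpentanoyloxy)briar-5(16)-en-19,7-olide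
Conditions: Ac2O, pyridine, DMAP (cat.), rt
Reagents that add atoms: acetic anhydride CC(=O)OC(C)=O
Why: Acylation of the secondary axial 14α-alcohol; the hindered tertiary 8-hydroxyl group is not acetylated under these conditions, and acetylation is faster than acyl migration from O13.

## Compound list

1 | (E)-4-acetoxy-2-methylbut-2-enal | CC(=O)OC/C=C(\C)C=O | starting material
2 | (E)-4-hydroxy-2-methylbut-2-enal | O=C/C(C)=C/CO | intermediate
3 | (E)-4-(tert-butyldimethylsilyloxy)-2-methylbut-2-enal | O=C/C(C)=C/CO[Si](C)(C)C(C)(C)C | intermediate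
4 | (E)-4-methoxybut-3-en-2-one | CO/C=C/C(C)=O | starting material
5 | 4-methoxybenzyl alcohol | COc1ccc(CO)cc1 | starting material
6 | (E)-4-(4-methoxybenzyloxy)but-3-en-2-one | CC(=O)/C=C/OCc1ccc(OC)cc1 | intermediate
7 | (E)-1-(4-methoxybenzyloxy)-3-(triethylsilyloxy)buta-1,3-diene | C=C(O[Si](CC)(CC)CC)/C=C/OCc1ccc(OC)cc1 | intermediate
8 | ring A aldehyde (1R,2S,6S)-6-[(tert-butyldimethylsilyloxy)methyl]-2-(4-methoxybenzyloxy)-1-methyl-4-(triethylsilyloxy)cyclohex-3-ene-1-carbaldehyde | O=C[C@@]2(C)[C@@H](OCc3ccc(OC)cc3)C=C(O[Si](CC)(CC)CC)C[C@@H]2CO[Si](C)(C)C(C)(C)C | intermediate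
9 | prop-2-yn-1-ol | C#CCO | starting material
10 | allylmagnesium bromide | C=CC[Mg]Br | starting material
11 | cyclic alkenylmagnesium alkoxide (3-allyl-2,5-dihydro-1,2-oxamagnesole) | C=CCC1=C[Mg]OC1 | intermediate
12 | (Z)-2-(chloromethylene)pent-4-en-1-ol | OC/C(CC=C)=C\Cl | intermediate
13 | (Z)-tert-butyl{[2-(chloromethylene)pent-4-en-1-yl]oxy}dimethylsilane | Cl/C=C(\CO[Si](C)(C)C(C)(C)C)CC=C | intermediate
14 | methoxy hydroperoxide: (Z)-4-(tert-butyldimethylsilyloxy)-3-(chloromethylene)-1-methoxybutyl hydroperoxide | Cl/C=C(\CO[Si](C)(C)C(C)(C)C)CC(OC)OO | intermediate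
15 | β,γ-unsaturated aldehyde: (Z)-4-(tert-butyldimethylsilyloxy)-3-(chloromethylene)butanal | Cl/C=C(\CO[Si](C)(C)C(C)(C)C)CC=O | intermediate
16 | (Z)-4-(tert-butyldimethylsilyloxy)-3-(chloromethylene)butan-1-ol | Cl/C=C(\CO[Si](C)(C)C(C)(C)C)CCO | intermediate
17 | (Z)-[4-bromo-2-(chloromethylene)butoxy](tert-butyl)dimethylsilane | Cl/C=C(\CO[Si](C)(C)C(C)(C)C)CCBr | intermediate
18 | Grignard reagent of 17 | Cl/C=C(\CO[Si](C)(C)C(C)(C)C)CC[Mg]Br | intermediate
19 | C2 alcohol (2S): 8 with CHO converted into CH(OH)CH2CH2C(=CHCl)CH2OTBS (Z) | Cl/C=C(\CO[Si](C)(C)C(C)(C)C)CC[C@H](O)[C@@]2(C)[C@@H](OCc3ccc(OC)cc3)C=C(O[Si](CC)(CC)CC)C[C@@H]2CO[Si](C)(C)C(C)(C)C | intermediate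
20 | C2 acetate of 19 | Cl/C=C(\CO[Si](C)(C)C(C)(C)C)CC[C@H](OC(C)=O)[C@@]2(C)[C@@H](OCc3ccc(OC)cc3)C=C(O[Si](CC)(CC)CC)C[C@@H]2CO[Si](C)(C)C(C)(C)C | intermediate
21 | silyloxy oxirane: 12β,13β-epoxide of 20 with 12α-OSiEt3 | Cl/C=C(\CO[Si](C)(C)C(C)(C)C)CC[C@H](OC(C)=O)[C@@]2(C)[C@@H](OCc3ccc(OC)cc3)[C@H](O4)[C@@]4(O[Si](CC)(CC)CC)C[C@@H]2CO[Si](C)(C)C(C)(C)C | intermediate
22 | 13β-triethylsilyloxy ketone | Cl/C=C(\CO[Si](C)(C)C(C)(C)C)CC[C@H](OC(C)=O)[C@@]2(C)[C@@H](OCc3ccc(OC)cc3)[C@H](O[Si](CC)(CC)CC)C(=O)C[C@@H]2CO[Si](C)(C)C(C)(C)C | intermediate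
23 | 13β-hydroxy 12-ketone: 20 with the enol ether converted into C12=O and 13β-OH | Cl/C=C(\CO[Si](C)(C)C(C)(C)C)CC[C@H](OC(C)=O)[C@@]2(C)[C@@H](OCc3ccc(OC)cc3)[C@H](O)C(=O)C[C@@H]2CO[Si](C)(C)C(C)(C)C | intermediate
24 | 4-methylpentanoic acid | CC(C)CCC(=O)O | starting material
25 | 13α-(4-methylpentanoyloxy) 12-ketone | Cl/C=C(\CO[Si](C)(C)C(C)(C)C)CC[C@H](OC(C)=O)[C@@]2(C)[C@@H](OCc3ccc(OC)cc3)[C@@H](OC(=O)CCC(C)C)C(=O)C[C@@H]2CO[Si](C)(C)C(C)(C)C | intermediate
26 | Mannich base: 11-(diisopropylaminomethyl) derivative of 25 (C11 unassigned) | Cl/C=C(\CO[Si](C)(C)C(C)(C)C)CC[C@H](OC(C)=O)[C@@]2(C)[C@@H](OCc3ccc(OC)cc3)[C@@H](OC(=O)CCC(C)C)C(=O)C(CN(C(C)C)C(C)C)[C@@H]2CO[Si](C)(C)C(C)(C)C | intermediate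
27 | 11-methylene 12-ketone (exocyclic enone: C20 installed) | Cl/C=C(\CO[Si](C)(C)C(C)(C)C)CC[C@H](OC(C)=O)[C@@]2(C)[C@@H](OCc3ccc(OC)cc3)[C@@H](OC(=O)CCC(C)C)C(=O)C(=C)[C@@H]2CO[Si](C)(C)C(C)(C)C | intermediate
28 | 12α-allylic alcohol | Cl/C=C(\CO[Si](C)(C)C(C)(C)C)CC[C@H](OC(C)=O)[C@@]2(C)[C@@H](OCc3ccc(OC)cc3)[C@@H](OC(=O)CCC(C)C)[C@@H](O)C(=C)[C@@H]2CO[Si](C)(C)C(C)(C)C | intermediate
29 | 11α,20-epoxy 12α-alcohol | Cl/C=C(\CO[Si](C)(C)C(C)(C)C)CC[C@H](OC(C)=O)[C@@]2(C)[C@@H](OCc3ccc(OC)cc3)[C@@H](OC(=O)CCC(C)C)[C@@H](O)[C@]4(CO4)[C@@H]2CO[Si](C)(C)C(C)(C)C | intermediate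
30 | 12α-acetate of 29 | Cl/C=C(\CO[Si](C)(C)C(C)(C)C)CC[C@H](OC(C)=O)[C@@]2(C)[C@@H](OCc3ccc(OC)cc3)[C@@H](OC(=O)CCC(C)C)[C@@H](OC(C)=O)[C@]4(CO4)[C@@H]2CO[Si](C)(C)C(C)(C)C | intermediate
31 | 9,16-diol (both primary TBS ethers removed) | Cl/C=C(\CO)CC[C@H](OC(C)=O)[C@@]2(C)[C@@H](OCc3ccc(OC)cc3)[C@@H](OC(=O)CCC(C)C)[C@@H](OC(C)=O)[C@]4(CO4)[C@@H]2CO | intermediate
32 | 16-chloride 9-alcohol | Cl/C=C(\CCl)CC[C@H](OC(C)=O)[C@@]2(C)[C@@H](OCc3ccc(OC)cc3)[C@@H](OC(=O)CCC(C)C)[C@@H](OC(C)=O)[C@]4(CO4)[C@@H]2CO | intermediate
33 | C9 aldehyde | Cl/C=C(\CCl)CC[C@H](OC(C)=O)[C@@]2(C)[C@@H](OCc3ccc(OC)cc3)[C@@H](OC(=O)CCC(C)C)[C@@H](OC(C)=O)[C@]4(CO4)[C@@H]2C=O | intermediate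
34 | tert-butyldimethyl(prop-2-yn-1-yloxy)silane | C#CCO[Si](C)(C)C(C)(C)C | starting material
35 | pinacolborane (4,4,5,5-tetramethyl-1,3,2-dioxaborolane) | CC1(C)OBOC1(C)C | starting material
36 | (E)-tert-butyldimethyl{[3-(4,4,5,5-tetramethyl-1,3,2-dioxaborolan-2-yl)allyl]oxy}silane | CC1(C)OB(/C=C/CO[Si](C)(C)C(C)(C)C)OC1(C)C | intermediate
37 | (E)-tert-butyldimethyl{[3-(4,4,5,5-tetramethyl-1,3,2-dioxaborolan-2-yl)prop-1-en-1-yl]oxy}silane | CC1(C)OB(C/C=C/O[Si](C)(C)C(C)(C)C)OC1(C)C | intermediate
38 | (8S,9R)-homoallylic alcohol (8,9-anti): 9-hydroxy 8-OTBS with C7 as a vinyl group | Cl/C=C(\CCl)CC[C@H](OC(C)=O)[C@@]2(C)[C@@H](OCc3ccc(OC)cc3)[C@@H](OC(=O)CCC(C)C)[C@@H](OC(C)=O)[C@]4(CO4)[C@@H]2[C@@H](O)[C@@H](O[Si](C)(C)C(C)(C)C)C=C | intermediate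
39 | C9 ketone | Cl/C=C(\CCl)CC[C@H](OC(C)=O)[C@@]2(C)[C@@H](OCc3ccc(OC)cc3)[C@@H](OC(=O)CCC(C)C)[C@@H](OC(C)=O)[C@]4(CO4)[C@@H]2C(=O)[C@@H](O[Si](C)(C)C(C)(C)C)C=C | intermediate
40 | (8S,9S)-alcohol (8,9-syn) | Cl/C=C(\CCl)CC[C@H](OC(C)=O)[C@@]2(C)[C@@H](OCc3ccc(OC)cc3)[C@@H](OC(=O)CCC(C)C)[C@@H](OC(C)=O)[C@]4(CO4)[C@@H]2[C@H](O)[C@@H](O[Si](C)(C)C(C)(C)C)C=C | intermediate
41 | 9-acetate of 40 | Cl/C=C(\CCl)CC[C@H](OC(C)=O)[C@@]2(C)[C@@H](OCc3ccc(OC)cc3)[C@@H](OC(=O)CCC(C)C)[C@@H](OC(C)=O)[C@]4(CO4)[C@@H]2[C@H](OC(C)=O)[C@@H](O[Si](C)(C)C(C)(C)C)C=C | intermediate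
42 | vicinal diol from the vinyl group of 41 (new carbinol centre unassigned) | Cl/C=C(\CCl)CC[C@H](OC(C)=O)[C@@]2(C)[C@@H](OCc3ccc(OC)cc3)[C@@H](OC(=O)CCC(C)C)[C@@H](OC(C)=O)[C@]4(CO4)[C@@H]2[C@H](OC(C)=O)[C@@H](O[Si](C)(C)C(C)(C)C)C(O)CO | intermediate
43 | C7 aldehyde (8R,9S): α-silyloxy β-acetoxy aldehyde | Cl/C=C(\CCl)CC[C@H](OC(C)=O)[C@@]2(C)[C@@H](OCc3ccc(OC)cc3)[C@@H](OC(=O)CCC(C)C)[C@@H](OC(C)=O)[C@]4(CO4)[C@@H]2[C@H](OC(C)=O)[C@@H](O[Si](C)(C)C(C)(C)C)C=O | intermediate
44 | allylchromium species: C16–CrCl2 derivative of 43 | Cl/C=C(\C[Cr](Cl)Cl)CC[C@H](OC(C)=O)[C@@]2(C)[C@@H](OCc3ccc(OC)cc3)[C@@H](OC(=O)CCC(C)C)[C@@H](OC(C)=O)[C@]4(CO4)[C@@H]2[C@H](OC(C)=O)[C@@H](O[Si](C)(C)C(C)(C)C)C=O | intermediate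
45 | ten-membered chlorohydrin (6S,7R,8S,9S): 6-chloro-7-hydroxy-5(16)-ene with 8-OTBS | C=C1CC[C@H](OC(C)=O)[C@@]2(C)[C@@H](OCc3ccc(OC)cc3)[C@@H](OC(=O)CCC(C)C)[C@@H](OC(C)=O)[C@]4(CO4)[C@@H]2[C@H](OC(C)=O)[C@@H](O[Si](C)(C)C(C)(C)C)[C@@H](O)[C@H]1Cl | intermediate
46 | 2-bromopropanoyl bromide | CC(Br)C(Br)=O | starting material
47 | 7-O-(2-bromopropanoyl) ester of 45 (both epimers at the bromine-bearing carbon) | C=C1CC[C@H](OC(C)=O)[C@@]2(C)[C@@H](OCc3ccc(OC)cc3)[C@@H](OC(=O)CCC(C)C)[C@@H](OC(C)=O)[C@]4(CO4)[C@@H]2[C@H](OC(C)=O)[C@@H](O[Si](C)(C)C(C)(C)C)[C@@H](OC(=O)C(C)Br)[C@H]1Cl | intermediate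
48 | 8-alcohol (TBS ether removed) | C=C1CC[C@H](OC(C)=O)[C@@]2(C)[C@@H](OCc3ccc(OC)cc3)[C@@H](OC(=O)CCC(C)C)[C@@H](OC(C)=O)[C@]4(CO4)[C@@H]2[C@H](OC(C)=O)[C@@H](O)[C@@H](OC(=O)C(C)Br)[C@H]1Cl | intermediate
49 | 8-ketone | C=C1CC[C@H](OC(C)=O)[C@@]2(C)[C@@H](OCc3ccc(OC)cc3)[C@@H](OC(=O)CCC(C)C)[C@@H](OC(C)=O)[C@]4(CO4)[C@@H]2[C@H](OC(C)=O)C(=O)[C@@H](OC(=O)C(C)Br)[C@H]1Cl | intermediate
50 | samarium ester enolate of 49 | C=C1CC[C@H](OC(C)=O)[C@@]2(C)[C@@H](OCc3ccc(OC)cc3)[C@@H](OC(=O)CCC(C)C)[C@@H](OC(C)=O)[C@]4(CO4)[C@@H]2[C@H](OC(C)=O)C(=O)[C@@H](OC(O[Sm](I)I)=CC)[C@H]1Cl | intermediate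
51 | lactone: 14-O-(4-methoxybenzyl) ether of the 14-deacetyl target | C=C1CC[C@H](OC(C)=O)[C@@]2(C)[C@@H](OCc3ccc(OC)cc3)[C@@H](OC(=O)CCC(C)C)[C@@H](OC(C)=O)[C@]4(CO4)[C@@H]2[C@H](OC(C)=O)[C@]2(O)[C@@H](C)C(=O)O[C@H]2[C@H]1Cl | intermediate
52 | 14-deacetyl target (14α-alcohol) | C=C1CC[C@H](OC(C)=O)[C@@]2(C)[C@@H](O)[C@@H](OC(=O)CCC(C)C)[C@@H](OC(C)=O)[C@]4(CO4)[C@@H]2[C@H](OC(C)=O)[C@]2(O)[C@@H](C)C(=O)O[C@H]2[C@H]1Cl | intermediate
53 | CNP0196150.1 (1S,2S,6S,7R,8R,9S,10S,11R,12R,13R,14R,17R)-2,9,12,14-tetraacetoxy-6-chloro-11,20-epoxy-8-hydroxy-13-(4-methylpentanoyloxy)briar-5(16)-en-19,7-olide | C=C1CC[C@H](OC(C)=O)[C@@]2(C)[C@@H](OC(C)=O)[C@@H](OC(=O)CCC(C)C)[C@@H](OC(C)=O)[C@]3(CO3)[C@@H]2[C@H](OC(C)=O)[C@]2(O)[C@@H](C)C(=O)O[C@H]2[C@H]1Cl | target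

## Step count and least certain steps

Total: 34 steps. Longest linear sequence: 27 steps (steps 6–20 and 23–34, from 9 to 53). The route through 1 is 26 steps.

**Step 5 (key step).** The cycloaddition of the β-substituted 2-methyl enal may be slow. Acid-promoted decomposition of the diene, or addition at the carbonyl group (hetero-Diels–Alder or aldol-type pathway), could then compete, and enantio- or endo selectivity could erode through a looser transition state.
Fallback: 3 and 7 are combined without catalyst (toluene, 110 °C, or under high pressure). This should give the endo adduct as a racemate, that is 8 together with the enantiomer of 8 F1. The enantiomers are separated by preparative chromatography on a chiral stationary phase, and the route is rejoined at 8. The approach changes from asymmetric catalysis to resolution.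

**Step 12.** Facial selectivity of the enol ether oxidation may be poor. The β face carries the axial C1 methyl group three atoms from C13, and the α face carries the pseudoaxial C14 ether, so attack from the α face can compete.
Fallback: setting out from 20, the oxidation then gives the 13α-hydroxy ketone F2. F2 is esterified with 24 under retention (carbodiimide, DMAP) and gives 25 directly. Both epimers therefore converge on 25, one by inversion and one by retention.

**Step 13.** The Mitsunobu displacement may fail through elimination or non-reaction, because the carboxylate must approach C13 alongside the axial C14–O bond.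
Fallback: setting out from 23, the alcohol is acylated with retention (24, carbodiimide, DMAP) to the 13β-ester F3. F3 is equilibrated through its enol with a tertiary amine base to the equatorial 13α-ester. The 13β-acyloxy group is syn-axial to the C1 methyl group, so thermodynamic control replaces the SN2 reaction. The route is rejoined at 25.

**Step 28.** Three things may go wrong. Excess divalent chromium may reduce the secondary allylic chloride of the product, with loss of the C7 oxygen by elimination. Relative configuration at C6/C7 may be low if the chloroallylchromium species does not equilibrate or the ring imposes a boat transition state. Oligomerisation may compete with closure of the ten-membered ring.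
Fallback: a redox-neutral, preformed allylmetal is used. Setting out from 41, the allylic chloride is converted with Bu3SnSnBu3 and Pd(PPh3)4 (zerovalent palladium) into the allylstannane F4. Lemieux–Johnson cleavage of the vinyl group then gives the stannyl aldehyde F5. InCl3 transmetallates F5 to an equilibrating allylindium species that should cyclise through a closed transition state. The route is rejoined at 45.

**Step 32.** Electron transfer to the α,α′-diacyloxy ketone may compete, with reductive loss of an acyloxy group. Retro-aldol opening of the samarium aldolate, or the wrong configuration at C17 from an unfavourable enolate geometry, is also possible.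
Fallback: carbenoid C–H insertion without a C8 ketone. Setting out from 45, O7 is acylated with 2-(tosylhydrazono)propanoyl chloride and treated with Et3N to give the 2-diazopropanoate F6. Rh2(O2CCPh3)4 should induce insertion into the C8–H bond with retention to give the 8-silyloxy lactone F7. HF·pyridine then frees the tertiary alcohol, and the route is rejoined at 51.

## Further compounds

F1 | step 5 | enantiomer of 8 | O=C[C@]2(C)[C@H](OCc3ccc(OC)cc3)C=C(O[Si](CC)(CC)CC)C[C@H]2CO[Si](C)(C)C(C)(C)C
F2 | step 12 | 13α-hydroxy 12-ketone (C13 epimer of 23) | Cl/C=C(\CO[Si](C)(C)C(C)(C)C)CC[C@H](OC(C)=O)[C@@]2(C)[C@@H](OCc3ccc(OC)cc3)[C@@H](O)C(=O)C[C@@H]2CO[Si](C)(C)C(C)(C)C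
F3 | step 13 | 13β-(4-methylpentanoyloxy) 12-ketone (C13 epimer of 25) | Cl/C=C(\CO[Si](C)(C)C(C)(C)C)CC[C@H](OC(C)=O)[C@@]2(C)[C@@H](OCc3ccc(OC)cc3)[C@H](OC(=O)CCC(C)C)C(=O)C[C@@H]2CO[Si](C)(C)C(C)(C)C
F4 | step 28 | allylstannane: 41 with C16–Cl replaced by C16–SnBu3 | Cl/C=C(\C[Sn](CCCC)(CCCC)CCCC)CC[C@H](OC(C)=O)[C@@]2(C)[C@@H](OCc3ccc(OC)cc3)[C@@H](OC(=O)CCC(C)C)[C@@H](OC(C)=O)[C@]4(CO4)[C@@H]2[C@H](OC(C)=O)[C@@H](O[Si](C)(C)C(C)(C)C)C=C
F5 | step 28 | stannyl aldehyde: 43 with C16–Cl replaced by C16–SnBu3 | Cl/C=C(\C[Sn](CCCC)(CCCC)CCCC)CC[C@H](OC(C)=O)[C@@]2(C)[C@@H](OCc3ccc(OC)cc3)[C@@H](OC(=O)CCC(C)C)[C@@H](OC(C)=O)[C@]4(CO4)[C@@H]2[C@H](OC(C)=O)[C@@H](O[Si](C)(C)C(C)(C)C)C=O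
F6 | step 32 | 7-O-(2-diazopropanoyl) ester of 45 | C=C1CC[C@H](OC(C)=O)[C@@]2(C)[C@@H](OCc3ccc(OC)cc3)[C@@H](OC(=O)CCC(C)C)[C@@H](OC(C)=O)[C@]4(CO4)[C@@H]2[C@H](OC(C)=O)[C@@H](O[Si](C)(C)C(C)(C)C)[C@@H](OC(=O)C(C)=[N+]=[N-])[C@H]1Cl
F7 | step 32 | 8-O-TBS ether of 51 | C=C1CC[C@H](OC(C)=O)[C@@]2(C)[C@@H](OCc3ccc(OC)cc3)[C@@H](OC(=O)CCC(C)C)[C@@H](OC(C)=O)[C@]4(CO4)[C@@H]2[C@H](OC(C)=O)[C@]2(O[Si](C)(C)C(C)(C)C)[C@@H](C)C(=O)O[C@H]2[C@H]1Cl
A1 | alternative 1 | ring A ketone with trans C9 silylmethyl and C2 aldol arms | CC(C)(C)[Si](C)(C)OC/C=C(\C)CC[C@H](O)[C@@]2(C)C(=O)[C@@H](OC(C)(C)O3)[C@@H]3C(OC)(OC)[C@@H]2C[Si](C)(C)OC(C)C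
A2 | alternative 1 | ring A enone (quinone monoketal diol acetonide) | CC1=CC(OC)(OC)[C@@H]2OC(C)(C)O[C@@H]2C1=O
A3 | alternative 1 | (E)-6-(tert-butyldimethylsilyloxy)-4-methylhex-4-enal | CC(C)(C)[Si](C)(C)OC/C=C(\C)CCC=O
A4 | alternative 2 | ten-membered C2,C7-diketone | C12(OCCO1)CCC(=O)[C@@]4(C)[C@@H](OC(C)(C)O5)[C@@H](O[Si](C)(C)C(C)(C)C)[C@@H]5C6(OCCO6)[C@@H]4[C@H](OCOC)[C@](O)([C@@H](C)COCOC)C(=O)C2
A5 | alternative 2 | tricyclic C2=C7 alkene | C12(OCCO1)CCC=7[C@@]4(C)[C@@H](OC(C)(C)O5)[C@@H](O[Si](C)(C)C(C)(C)C)[C@@H]5C6(OCCO6)[C@@H]4[C@H](OCOC)[C@](O)([C@@H](C)COCOC)C=7C2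
A6 | alternative 2 | dehydroabietic acid | CC(C)C1=CC2=C(C=C1)[C@]3(CCC[C@@]([C@@H]3CC2)(C)C(=O)O)C
A7 | alternative 3 | C8-silyloxy γ-lactone on the ten-membered ring | [C@@H]1(COCc6ccc(OC)cc6)CC[C@H](OC(C)=O)[C@@]2(C)[C@@H](OC(C)(C)O5)[C@@H](O[Si](C)(C)C(C)(C)C)[C@@H]5C(=C)[C@@H]2[C@H](OC(C)=O)[C@]2(O[Si](CC)(CC)CC)[C@@H](C)C(=O)O[C@H]2[C@H]1Cl
A8 | alternative 3 | C7 2-diazopropanoate with C8–H triethylsilyl ether | [C@@H]1(COCc6ccc(OC)cc6)CC[C@H](OC(C)=O)[C@@]2(C)[C@@H](OC(C)(C)O5)[C@@H](O[Si](C)(C)C(C)(C)C)[C@@H]5C(=C)[C@@H]2[C@H](OC(C)=O)[C@@H](O[Si](CC)(CC)CC)[C@@H](OC(=O)C(C)=[N+]=[N-])[C@H]1Cl
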